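Left-handed product cannot reach 63% of the charge at 5.00 h in the dawn run if left-handed substrate, half of that charge, merely reacts, so right-handed substrate must also be turning into left-handed substrate while both react.

common to all: free catalyst 0.92 mM; added ligand 3.9 mM
- dawn: left-handed substrate 0.27 M; right-handed substrate 0.27 M; reagent 1.6 M; impurity 0.30 mM; run made earlier
- dusk: left-handed substrate 0.60 M; right-handed substrate 0.60 M; reagent 1.6 M; impurity 0.30 mM; run made earlier
- winter: left-handed substrate 0.40 M; right-handed substrate 0.40 M; reagent 1.6 M; impurity 0.60 mM; run made earlier
- flask: left-handed substrate 0.40 M; right-handed substrate 0.40 M; reagent 1.60 M; impurity 0.30 mM; time 5.0 h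

| run | time / h | left-handed product / % | right-handed product / % | left-handed substrate / % |
|---|---|---|---|---|
| dawn | 0.667 | 38 | 17 | 19 |
| dawn | 1.33 | 47 | 27 | 10 |
| dawn | 2.00 | 54 | 29 | 8 |
| dawn | 3.00 | 58 | 32 | 3 |
| dawn | 4.00 | 62 | 32 | 1 |
| dawn | 5.00 | 63 | 33 | 5 |
| dusk | 0.417 | 28 | 15 | 27 |
| dusk | 0.667 | 35 | 17 | 20 |
| dusk | 1.00 | 39 | 21 | 18 |
| dusk | 1.33 | 45 | 22 | 15 |
| dusk | 2.00 | 48 | 25 | 10 |
| dusk | 3.00 | 57 | 30 | 10 |
| dusk | 5.00 | 61 | 29 | 3 |
| winter | 0.417 | 20 | 7 | 32 |
| winter | 0.833 | 29 | 13 | 26 |
| winter | 1.33 | 37 | 15 | 21 |
| winter | 2.50 | 50 | 22 | 14 |
| winter | 5.00 | 54 | 28 | 8 |

(scatter of a reading: 1.5 percentage points)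

- free catalyst is single-handed; left-handed substrate and right-handed substrate are mirror images of each other, charged as a racemate, each of them at the stated concentration
- an excess is below zero if the other one leads

1. excess of left-handed product over right-handed product in the product at 6.0 min
2. excess of left-handed product over right-handed product in the product at 5.0 h
3. part of the left-handed substrate and right-handed substrate charged together that has reacted at 5.0 h

The quantity to carry is the preference: how many times faster left-handed substrate becomes product than right-handed substrate at equal amounts of the two, the selectivity factor. Averaged over the first reading of each run, left-handed product stands at 28.7%, right-handed product at 13.0%, left-handed substrate at 26.0% and, by difference, right-handed substrate at 32.3%.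

Counting what is left, the ratio of the logarithms of the two fractions remaining gives 1.50. Counting what was made gives 2.21. The two part, and the fraction left cheats: left-handed substrate stands lower than right-handed substrate, so racemization refills it and hides part of its consumption. The product count needs one correction, the mean right-handed substrate over the mean left-handed substrate, each mean taken between the charge and the averaged first reading, which gives a preference of 2.39, a reading with the scatter of its readings.

With equal substrates, the excess in fresh product is the preference less one over the preference plus one, 41.0%. This reckoning commits to that figure for the flask at 6.0 min, earlier than any reading, and offers nothing separate for the end.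

The forecast gives an excess of 36% at 6.0 min and 32% at 5.0 h, with 93% reacted at 5.0 h, and notes that “early values may run slightly high”. Its early excess lies below this reckoning.

The flask gives an excess of 41.1% at 6.0 min and 31.8% at 5.0 h, with 95.2% reacted at 5.0 h.

    reagent + free catalyst + left-handed substrate → free catalyst + left-handed product (k = 2800 /M²/h)
    reagent + free catalyst + right-handed substrate → free catalyst + right-handed product (k = 1100 /M²/h)
    left-handed substrate ⇌ right-handed substrate (k = 0.930 /h)
    free catalyst + impurity → spent catalyst A (k = 2.00 × 10⁵ /M/h)
    free catalyst → spent catalyst B (k = 0.220 /h)
    free catalyst + added ligand ⇌ idle complex, settled at all times (K = 69.0 /M)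

At 0.509 h the flask uses left-handed substrate 1.7 times as fast by its product path as by the forward racemization step alone, and at 0.500 h left-handed substrate stands at 22.4% against 31.8% of right-handed substrate. The preference times that ratio of substrates makes fresh product in the flask at that moment 1.68 left to right, an excess of 25.4%, lower than the 41.1% of the product at 6.0 min. In the neighbour flask with 2.3 × 10⁻⁴ M of free catalyst, less than its 0.30 mM of impurity, the substrates stand at 48.9% and 48.9% at 5.00 h, so the reckoned excess is 41.0% again, and that flask holds 43.2%.

The readings are simulated for an exercise; the scatter is artificial.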